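**Plan**
The single 17-membered ring is numbered N1–C2(nonyl)–C3–C4(=O)–N5–C6–C7–C8–N9–C10–C11–C12–C13–N14–C15–C16–C17. It holds a β-amino amide N1–C2–C3–C4(=O)–N5 whose β-carbon C2 is the only stereocentre, and N5 through N1 is an intact spermine chain.
Retrosynthetic cuts, in order: N1–C2 (back to a C2 ketone and the distal primary amine), then the amide C4–N5, then C2–C3 (decanoyl carbon to malonyl carbon).
Forward: spermine is desymmetrised as its tri-Boc derivative, C2–C3 is made on Meldrum's acid, the acylketene from that adduct forms C4–N5, acid frees the polyamine, and the ring closes last.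
Stereochemistry: C2 (R) is created in the ring closure by enzyme-controlled hydride transfer from NADPH to the cyclic iminium; no later step can erode it.

Key step: step 5

Remark: the target is taken as the free base drawn, and the imine reductase of step 5 is assumed to be a variant found by panel screening (and directed evolution if needed) for the R sense at C2; enzymes of both facial preferences exist in this class.

**Route**

Step 1
Reactants: 1 spermine
Product: 4 N1,N4,N9-tri-Boc-spermine, via mono-N-trifluoroacetylspermine 2 (not isolated), via N-trifluoroacetyl-tri-Boc-spermine 3 (not isolated)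
Conditions: CF3CO2Et (1.0 equiv), MeOH, −78 → 0 °C; Boc2O (4 equiv), 0 → 25 °C; conc. aq. NH3, 25 °C (one pot); chromatography
Reagents that add atoms: di-tert-butyl dicarbonate, CC(C)(C)OC(=O)OC(=O)OC(C)(C)C; ethyl trifluoroacetate, CCOC(=O)C(F)(F)F (its trifluoroacetyl group is carried only by 2 and 3 and is removed before 4)
Why: At low temperature ethyl trifluoroacetate acylates only primary amines and one equivalent caps one terminus on average (selective N-trifluoroacetylation), Boc2O then converts the three remaining nitrogens into carbamates, and ammonia cleaves the base-labile trifluoroacetamide while the Boc groups stay, a standard one-pot desymmetrisation of polyamines.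

Step 2
Reactants: 5 Meldrum's acid; 6 decanoyl chloride
Product: 7 decanoyl Meldrum's acid (5-(1-hydroxydecylidene)-2,2-dimethyl-1,3-dioxane-4,6-dione)
Conditions: pyridine (2.2 equiv), CH2Cl2, 0 → 25 °C; 1 M aq. HCl wash; used crude
Reagents that add atoms: none
Why: C-Acylation of the acidic methylene of Meldrum's acid by the acid chloride with pyridine as base (Oikawa–Yonemitsu acylation) should give the enolised acyl Meldrum's acid and forms the future C2–C3 bond.

Step 3
Reactants: 4 N1,N4,N9-tri-Boc-spermine; 7 decanoyl Meldrum's acid
Product: 9 N-(3-oxododecanoyl)-tri-Boc-spermine, via decanoylketene 8 (not isolated)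
Conditions: toluene, 90 °C, 3 h
Reagents that add atoms: none
Why: On warming, 7 fragments with loss of acetone and CO2 to the acylketene 8, which is trapped by the primary amine, the only nucleophilic nitrogen of 4, to give the β-keto amide (acylketene aminolysis of an acyl Meldrum's acid); the carbamate N–H groups should not compete.

Step 4
Reactants: 9 N-(3-oxododecanoyl)-tri-Boc-spermine
Product: 10 N-(3-oxododecanoyl)spermine trihydrochloride
Conditions: 4 M HCl in 1,4-dioxane, 0 → 25 °C; trituration with Et2O
Reagents that add atoms: hydrogen chloride, Cl (three equivalents retained in the salt)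
Why: Acidolysis of the three tert-butyl carbamates (Boc removal) should leave the acid-stable β-keto amide untouched and deliver the polyamine as its trihydrochloride, in which no nitrogen is free to condense with the ketone on storage.

Step 5
Reactants: 10 N-(3-oxododecanoyl)spermine trihydrochloride
Product: 13 (2R)-2-nonyl-1,5,9,14-tetraazacycloheptadecan-4-one, via macrocyclic Z-enaminone 11 (not isolated), via macrocyclic imine 12 (not isolated)
Conditions: purified (R)-selective imine reductase (reductive aminase type), NADP+ (cat.), glucose dehydrogenase, D-glucose (1.5 equiv), KH2PO4/K2HPO4 buffer pH 8.0 (held with KOH), 2 mM in 10, 30 °C; then sulfonic acid cation-exchange resin, elution with aq. NH3, lyophilisation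
Reagents that add atoms: none
Why: Proposed new method: in the buffer the freed primary amine (future N1) condenses reversibly with the C2 ketone, which the neighbouring amide carbonyl activates, to give the hydrogen-bonded Z-enaminone 11 in equilibrium with the imine tautomer 12, and the enzyme binds the protonated imine and transfers the NADPH hydride to one face of C2, the only irreversible event. The closest known reaction type is the imine-reductase (reductive-aminase) amination of β-keto esters with primary amines to N-alkyl β-amino esters, together with intramolecular imine-reductase cyclisations that so far reach only five- to seven-membered rings. The 17-membered ring closes by 17-exo-trig attack of N1 on the ketone followed by dehydration, under thermodynamic control at high dilution, so that open-chain oligomeric adducts revert and only the reduced macrocycle should accumulate. C2 is set as R by catalyst control alone, through the face of the iminium that the chosen variant presents to the nicotinamide hydride, since the substrate has no other stereocentre. The step needs site selectivity for N1 over N9 and N14 and chemoselectivity for C=N over C=O: N9 could only close a strained eight-membered ring, N14 would have to form a crowded tertiary iminium that cannot become the chelated enaminone, enzymes of this class leave the ketone itself unreduced, and the protonated secondary amines keep the substrate water-soluble without taking part.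

**Compound list**
1 | spermine (N,N'-bis(3-aminopropyl)butane-1,4-diamine) | NCCCNCCCCNCCCN | starting material
2 | mono-N-trifluoroacetylspermine (one terminal NH2 capped) | FC(F)(F)C(=O)NCCCNCCCCNCCCN | intermediate (not isolated)
3 | N-trifluoroacetyl-tri-Boc-spermine (trifluoroacetamide at one terminus, Boc on the two inner nitrogens and on the other terminus) | FC(F)(F)C(=O)NCCCN(C(=O)OC(C)(C)C)CCCCN(C(=O)OC(C)(C)C)CCCNC(=O)OC(C)(C)C | intermediate (not isolated)
4 | N1,N4,N9-tri-Boc-spermine (one terminal NH2 free) | NCCCN(C(=O)OC(C)(C)C)CCCCN(C(=O)OC(C)(C)C)CCCNC(=O)OC(C)(C)C | intermediate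
5 | Meldrum's acid (2,2-dimethyl-1,3-dioxane-4,6-dione) | CC1(C)OC(=O)CC(=O)O1 | starting material
6 | decanoyl chloride | CCCCCCCCCC(=O)Cl | starting material
7 | decanoyl Meldrum's acid, enol form (5-(1-hydroxydecylidene)-2,2-dimethyl-1,3-dioxane-4,6-dione) | CCCCCCCCCC(O)=C1C(=O)OC(C)(C)OC1=O | intermediate
8 | decanoylketene (3-oxododec-1-en-1-one) | CCCCCCCCCC(=O)C=C=O | intermediate (not isolated)
9 | N-(3-oxododecanoyl)-tri-Boc-spermine (3-oxododecanamide of the free terminus of 4) | CCCCCCCCCC(=O)CC(=O)NCCCN(C(=O)OC(C)(C)C)CCCCN(C(=O)OC(C)(C)C)CCCNC(=O)OC(C)(C)C | intermediate
10 | N-(3-oxododecanoyl)spermine trihydrochloride (N-[3-({4-[(3-aminopropyl)amino]butyl}amino)propyl]-3-oxododecanamide · 3 HCl) | CCCCCCCCCC(=O)CC(=O)NCCCNCCCCNCCCN.Cl.Cl.Cl | intermediate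
11 | (2Z)-2-nonyl-1,5,9,14-tetraazacycloheptadec-2-en-4-one (chelated enaminone) | CCCCCCCCC/C1=C/C(=O)NCCCNCCCCNCCCN1 | intermediate (not isolated)
12 | 2-nonyl-1,5,9,14-tetraazacycloheptadec-1-en-4-one (cyclic imine) | CCCCCCCCCC1=NCCCNCCCCNCCCNC(=O)C1 | intermediate (not isolated)
13 | (2R)-2-nonyl-1,5,9,14-tetraazacycloheptadecan-4-one | CCCCCCCCC[C@@H]1CC(=O)NCCCNCCCCNCCCN1 | target

**Count**
Total steps: 5. Longest linear sequence: 4 steps (1 → 4 → 9 → 10 → 13, or 5 and 6 → 7 → 9 → 10 → 13).

**Steps most likely to fail**

Step 5. The enzyme may not turn over because the 17-atom chain does not fold into a reducible cyclic iminium in the active site. Hydride delivery may also show poor facial selectivity, or occur on an iminium formed at N14. The fallback sets out from spermine 1 and comes back at 13, using known chemistry and closing the ring at the amide instead. Spermine 1 in threefold excess is added in MeOH at 25–50 °C to methyl (E)-dodec-2-enoate (CCCCCCCCC/C=C/C(=O)OC). This aza-Michael addition at a primary nitrogen should give racemic methyl 3-{[3-({4-[(3-aminopropyl)amino]butyl}amino)propyl]amino}dodecanoate F1. The tetraamino ester is lactamised between N5 and C4 with Sb(OEt)3 as template in refluxing toluene at about 5 mM, a template macrolactamisation known for polyamino esters of this ring size. This should give racemic 2-nonyl-1,5,9,14-tetraazacycloheptadecan-4-one F2. Resolution by preparative chromatography on a chiral stationary phase, or by fractional crystallisation of its salts with a dibenzoyltartaric acid, should give 13.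

Step 1. The statistical mono-trifluoroacetylation may over- and under-acylate, so that too little mono-protected amine is recovered from the mixture. The fallback sets out from 1 and comes back at 10, and moves the statistical event to the acylation, where the excess diamine can be recovered. Both primary amines are capped with CF3CO2Et (2.2 equiv, MeOH, −78 → 0 °C) to give N1,N12-bis(trifluoroacetyl)spermine F3. Boc2O in the same pot gives N1,N12-bis(trifluoroacetyl)-N4,N9-di-Boc-spermine F4, and conc. aq. NH3 frees both termini to give N4,N9-di-Boc-spermine F5. A threefold excess of this diamine is heated with 7 in toluene to give N1-(3-oxododecanoyl)-N4,N9-di-Boc-spermine F6. This is taken without storage into HCl in slightly wet 1,4-dioxane, which removes both Boc groups and hydrolyses any enaminone formed between the free amine and the ketone, to give 10.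

Step 3. During thermal generation of the acylketene, unreacted amine may condense with the newly formed ketone to an enaminone, or a Boc group may be lost at 90 °C. The fallback sets out from 7 and comes back at 9, and forms the amide at room temperature from a β-keto thioester. Compound 7 is heated with 2-methylpropane-2-thiol in toluene to give S-tert-butyl 3-oxododecanethioate F7. This is coupled with amine 4 using AgO2CCF3 and Et3N in THF at 25 °C (thiophile-promoted aminolysis of a β-keto thioester) to give 9.

**Further compounds**
F1 | step 5 | methyl 3-{[3-({4-[(3-aminopropyl)amino]butyl}amino)propyl]amino}dodecanoate (racemic) | CCCCCCCCCC(CC(=O)OC)NCCCNCCCCNCCCN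
F2 | step 5 | 2-nonyl-1,5,9,14-tetraazacycloheptadecan-4-one (racemic) | CCCCCCCCCC1CC(=O)NCCCNCCCCNCCCN1
F3 | step 1 | N1,N12-bis(trifluoroacetyl)spermine | FC(F)(F)C(=O)NCCCNCCCCNCCCNC(=O)C(F)(F)F
F4 | step 1 | N1,N12-bis(trifluoroacetyl)-N4,N9-di-Boc-spermine | FC(F)(F)C(=O)NCCCN(C(=O)OC(C)(C)C)CCCCN(C(=O)OC(C)(C)C)CCCNC(=O)C(F)(F)F
F5 | step 1 | N4,N9-di-Boc-spermine | NCCCN(C(=O)OC(C)(C)C)CCCCN(C(=O)OC(C)(C)C)CCCN
F6 | step 1 | N1-(3-oxododecanoyl)-N4,N9-di-Boc-spermine | CCCCCCCCCC(=O)CC(=O)NCCCN(C(=O)OC(C)(C)C)CCCCN(C(=O)OC(C)(C)C)CCCN
F7 | step 3 | S-tert-butyl 3-oxododecanethioate | CCCCCCCCCC(=O)CC(=O)SC(C)(C)C
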